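## Structural features

The target is a trans-fused bicyclo[5.3.0]decane of the daucane type in which a cyclopentane (C1–C5) and a cycloheptane (C1, C5–C10) share the C1–C5 bond; the numbering used throughout is C1 (ring-fusion carbon with the angular methyl), C2 and C3 (CH2), C4 (carbinol carbon with the isopropyl group), C5 (ring-fusion CH), C6 (CH–OBz), C7 (CH2), C8 (oxirane carbon with methyl), C9 (oxirane CH) and C10 (CH2), and β denotes the face of the C1 methyl group. Six stereocentres are present, C1 (R, quaternary), C4 (R, OH β and isopropyl α), C5 (S, H α), C6 (S, benzoate α), C8 (R) and C9 (S, oxirane on the α face); C4, C5 and C6 are contiguous and C1 is bonded to C5. The fragile groups are the trisubstituted oxirane (acid, Lewis acid, hydride, and transannular attack by the C4 hydroxyl, which sits behind C8), the benzoate (nucleophiles, base) and, in any precursor with a C6 ketone, the tertiary aldol unit C4(OH)–C5–C6(=O) (retro-aldol, dehydration, epimerisation at C5). The real difficulty is the trans ring fusion between the quaternary C1 and C5, because ring closures that bond a tether to an sp2 C5 give the cis isomer and enolate trapping next to C1 must tell CH3 from CH2R, together with the C4/C5/C6 triad in which the tertiary hydroxyl is cis to C6 on the five-membered ring. The feature exploited is that C5–C6–C7–C8–C9 of the seven-membered ring can be drawn as a skipped diene C5=C6/C8=C9 around the C7 methylene, with C10 on C9 and the quaternary C1 closing the ring: the retron of a cis-divinylcyclopropane rearrangement in which C6, C7 and C8 formed the cyclopropane and C1–C10 is the bond made. In one sentence, the route rearranges a cyclopropane that carries a vinyl group on C8 and a 2-methyl-5-oxocyclopentenyl group on C6, cis to each other, into the bicyclic cyclohepta-1,4-dienone, closing the seven-membered ring and creating C1 by chirality transfer. After that the stereocentres are relayed: a C6 carbinol steers an oxirane onto C4=C5, gives its hydrogen to C5 in a stereospecific 1,2-shift (C4 and C5 in one event), is re-set by internal hydride delivery from the C4 hydroxyl, and finally steers the C8–C9 oxirane.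

## Logic of the disconnections

20 ⇒ 19. The ester C–O bond at C6 is cut. The benzoate is the group most exposed to nucleophiles and base, so it goes on last, and the free C6 hydroxyl is needed one step earlier as a directing group. The forward step must acylate the secondary hydroxyl beside an inert tertiary one without opening the oxirane.

19 ⇒ 18. Both C–O bonds of the oxirane (C8–O, C9–O) are cut. This removes two stereocentres and the most acid-labile group, leaving a trisubstituted alkene that survives all earlier steps. The forward step must deliver oxygen to the α face; the homoallylic 6α-hydroxyl and the β-methyl on C1 both favour that face.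

18 ⇒ 17. The C6–H bond is cut, giving a C6 ketone and removing the C6 stereocentre. The forward step must deliver hydride to the β face of C6, which internal delivery from the β-hydroxyl on C4 provides.

17 ⇒ 14 (through 15 and 16). The C5–H bond is cut and the hydrogen returned to C6, with the C6 carbonyl oxygen becoming a carbinol and the C4 oxygen closing onto C5 as an oxirane. The ring-fusion centre C5 and the tertiary carbinol C4 thereby collapse into one oxirane face. The forward step is a 1,2-hydride shift that must open the oxirane at C5 and not at C4, with the C6–H anti to the breaking C5–O bond.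

14 ⇒ 13. The two C–O bonds of the C4–C5 oxirane are cut, leaving a tetrasubstituted alkene and an allylic carbinol at C6. The forward step must put oxygen on the face of the carbinol and leave C8=C9 alone.

13 ⇒ 12. The C6–H bond is cut to an enone. The C6 carbinol is a temporary control element, so its configuration relative to C1 must be set by the reagent.

12 ⇒ 11 ⇒ 10. The enone is transposed back (C6=O and C4=C5 to C4–OH and C5=C6) and the C4–isopropyl bond is cut. This leaves a dienone without the isopropyl group. The configuration at C4 in 11 is irrelevant because the transposition erases it.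

10 ⇒ 9. The C1–C10 bond is cut and C6–C8 reconnected. The seven-membered ring and the quaternary centre C1 reduce to a cyclopropane with two stereocentres, and the positions of both ring alkenes and of the C8 methyl are fixed by the connectivity of 9. The forward step demands that the two alkenyl groups stand cis and that the 3,3-shift stays concerted.

9 ⇒ 8 ⇒ 7. The C9=C10 double bond is cut (methylenation) and the aldehyde taken back to the primary alcohol. The alcohol is the handle for the next disconnection.

7 ⇒ 6. The C6–C7 and C7–C8 bonds are cut (methylene transfer). The cis relation on the ring becomes the Z geometry of an allylic alcohol, and the two cyclopropane centres become one face selection by a chiral ligand.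

6 ⇒ 4 + 2 (through 5). The sp2–sp2 bond C5–C6 is cut. Both partners are one step from commercial materials; the coupling must retain the Z geometry.

4 ⇒ 3 and 2 ⇒ 1. The C8–CH3 and C6–I bonds are cut back to the alkyne, where anti addition across the triple bond must place iodine cis to the CH2OH group. The C5–Br bond is cut back to the enone.

## Other disconnections considered

Alternative 1: The cut most chemists would draw first is C8=C9 by ring-closing metathesis. The cyclopentane would be built from 1 by conjugate allylation at C1 and aldol trapping at C5, giving diene A1, and metathesis would give hydroxy ketone A2. The chosen plan is preferred because in this alternative the trans relation C1/C5 rests on enolate trapping next to a quaternary carbon whose two groups (CH3 and CH2R) differ little in size. The aldol must also occur at the more hindered α-carbon, and A2 carries C5–H α to a cyclopentanone, where drift to the cis-fused isomer is a standing risk. The metathesis itself sets no stereocentre, so the step count is similar while the stereocontrol is weaker.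

Alternative 2: C6–C7 and C1–C10 are cut together. The forward step is an intermolecular dirhodium-carbenoid cyclopropanation/Cope sequence (formal (4+3), Rh2(DOSP)4 of the handedness that delivers the (8aR) product) between isoprene and diazo ester A3, giving bicyclic ester A4 in two steps from an enone acetate. It is not chosen because isoprene offers two terminal alkenes and, on the substituted one, a choice of methyl or vinyl cis to the carbenoid alkenyl group, so both regiochemistry and cis/trans selection are open. The ester carbon on C6 would also have to be exchanged for oxygen by C–C cleavage, which costs the steps saved.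

Alternative 3: C4–C5 is cut (intramolecular aldol) with the seven-membered ring already in place, from diketone A5 directly to aldol 17. It is not chosen because closing a five-membered ring onto the sp2 C5 of a ring enolate from a tether on C1 delivers the new bond to the tether face, which should give the cis-fused aldol A6. Reaching 17 would then depend on retro-aldol equilibration of a dehydration-prone tertiary aldol, and A5 needs its own multi-step asymmetric synthesis of the quaternary centre.

Key step: step 7

## Route

Step 1
Reactants: 1 3-methylcyclopent-2-en-1-one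
Product: 2 2-bromo-3-methylcyclopent-2-en-1-one
Conditions: Br2, CH2Cl2, 0 °C; then Et3N, 0 °C to rt
Reagents that add atoms: bromine BrBr
Why: Bromine adds across the enone and triethylamine eliminates HBr from the dibromide (addition–elimination), which gives the α-bromoenone; no stereocentre is formed.

Step 2
Reactants: 3 prop-2-yn-1-ol
Product: 4 (2Z)-3-iodo-2-methylprop-2-en-1-ol
Conditions: MeMgBr (2.5 equiv), CuI (10 mol%), THF/Et2O, −10 °C to rt; then I2, −78 to 0 °C
Reagents that add atoms: methylmagnesium bromide C[Mg]Br; iodine II
Why: Copper-catalysed anti-carbomagnesiation of the propargylic alkoxide puts the methyl group on C8 and magnesium on C6 in a five-membered chelate cis to the CH2O group; iodinolysis with retention should give the Z iodide.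

Step 3
Reactants: 4 (2Z)-3-iodo-2-methylprop-2-en-1-ol; 2 2-bromo-3-methylcyclopent-2-en-1-one
Product: 6 2-[(1Z)-3-hydroxy-2-methylprop-1-en-1-yl]-3-methylcyclopent-2-en-1-one, via alkenyl pinacol boronate 5 (not isolated)
Conditions: B2pin2, PdCl2(dppf) (3 mol%), KOPh, PhMe, 50 °C; then 2, aq. K3PO4, 70 °C
Reagents that add atoms: none
Why: Miyaura borylation of the alkenyl iodide followed in the same flask by Suzuki–Miyaura coupling with the α-bromoenone forms the C5–C6 bond; both steps proceed with retention of alkene geometry, so the CH2OH group stays cis to the ring.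

Step 4
Reactants: 6 2-[(1Z)-3-hydroxy-2-methylprop-1-en-1-yl]-3-methylcyclopent-2-en-1-one
Product: 7 2-[(1R,2S)-2-(hydroxymethyl)-2-methylcyclopropyl]-3-methylcyclopent-2-en-1-one
Conditions: Et2Zn, CH2I2 (to Zn(CH2I)2·DME), (4R,5R)-2-butyl-N,N,N′,N′-tetramethyl-1,3,2-dioxaborolane-4,5-dicarboxamide (1.2 equiv, recovered), CH2Cl2, −10 °C to rt
Reagents that add atoms: diiodomethane ICI
Why: Charette asymmetric Simmons–Smith cyclopropanation: the zinc alkoxide bound to the chiral boronate directs methylene to one face of the allylic alkene (the Si face at C8 by the accepted model for the (4R,5R) ligand), and stereospecific syn addition turns the Z geometry into the cis relation of cyclopentenyl and CH2OH, setting C6 and C8. The tetrasubstituted enone alkene is electron-poor and undirected and should not react.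

Step 5
Reactants: 7 2-[(1R,2S)-2-(hydroxymethyl)-2-methylcyclopropyl]-3-methylcyclopent-2-en-1-one
Product: 8 (1S,2R)-1-methyl-2-(2-methyl-5-oxocyclopent-1-en-1-yl)cyclopropane-1-carbaldehyde
Conditions: Dess–Martin periodinane, NaHCO3, CH2Cl2, 0 °C to rt
Reagents that add atoms: none
Why: Dess–Martin oxidation of the primary alcohol; the aldehyde sits on a quaternary carbon and cannot epimerise.

Step 6
Reactants: 8 (1S,2R)-1-methyl-2-(2-methyl-5-oxocyclopent-1-en-1-yl)cyclopropane-1-carbaldehyde
Product: 9 2-[(1R,2R)-2-ethenyl-2-methylcyclopropyl]-3-methylcyclopent-2-en-1-one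
Conditions: Ph3PCH3Br, KN(SiMe3)2, THF, −78 to 0 °C (1.05 equiv of ylide)
Reagents that add atoms: methyltriphenylphosphonium bromide C[P+](c1ccccc1)(c1ccccc1)c1ccccc1.[Br-]
Why: Wittig methylenation adds C10; the aldehyde is far more electrophilic than the hindered, conjugated ring ketone, and any dihydrooxepine valence tautomer of 8 (retro-Claisen) is in equilibrium with the aldehyde and is drained by the olefination.

Step 7
Reactants: 9 2-[(1R,2R)-2-ethenyl-2-methylcyclopropyl]-3-methylcyclopent-2-en-1-one
Product: 10 (8aR)-6,8a-dimethyl-1,2,8,8a-tetrahydroazulen-3(5H)-one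
Conditions: PhMe (0.02 M), BHT (cat.), 120 °C, sealed tube
Reagents that add atoms: none
Why: The two alkenyl groups of 9 stand cis on the cyclopropane, so the vinyl carbon C10 and the ring carbon C1 can meet in a boat-shaped six-centre transition state (3,3-sigmatropic shift; the closest known reaction type is the cis-divinylcyclopropane to cyclohepta-1,4-diene rearrangement, here on a 2-acyl-1,5-diene). The cyclopropane σ bond C6–C8 breaks while C1–C10 forms, so the seven-membered ring is closed by enlargement of the three-membered ring (3 to 7 atoms), and the new double bonds appear at C5=C6 and C8=C9 with the C8 methyl already in place. Release of ring strain and conjugation of the new C5=C6 bond with the ketone should make the step irreversible. C1 is the only new stereocentre: in the boat transition state C10 can reach only the cyclopentene face that lies over the cyclopropane, so the configuration of C6/C8 is transferred to C1 (C10 α, methyl β) without any need to tell CH3 from CH2. The selectivity needed is that the concerted path outruns homolysis of the doubly allylic C6–C8 bond; the cis geometry fixed in step 4 and the strain release favour this, although the C1 methyl points into the boat and raises the barrier above that of the parent system, hence 120 °C. There is no regiochemical ambiguity because both termini are defined by the substrate.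

Step 8
Reactants: 10 (8aR)-6,8a-dimethyl-1,2,8,8a-tetrahydroazulen-3(5H)-one
Product: 11 (8aR)-6,8a-dimethyl-3-(propan-2-yl)-1,2,3,5,8,8a-hexahydroazulen-3-ol (both epimers at the carbinol carbon)
Conditions: iPrMgCl, LaCl3·2LiCl, THF, −78 to 0 °C
Reagents that add atoms: isopropylmagnesium chloride CC(C)[Mg]Cl
Why: 1,2-Addition of the Grignard reagent to the enone carbonyl, with the lanthanum salt suppressing enolisation, reduction and conjugate addition; the configuration at C4 does not matter because the next step erases it.

Step 9
Reactants: 11 (8aR)-6,8a-dimethyl-3-(propan-2-yl)-1,2,3,5,8,8a-hexahydroazulen-3-ol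
Product: 12 (8aR)-6,8a-dimethyl-3-(propan-2-yl)-1,2,8,8a-tetrahydroazulen-4(5H)-one
Conditions: 2,2,6,6-tetramethyl-1-oxopiperidinium tetrafluoroborate (1.5 equiv), MeCN, rt
Reagents that add atoms: none
Why: Oxidative 1,3-transposition of a tertiary allylic alcohol (Babler–Dauben type, here with an oxoammonium salt under near-neutral conditions): oxygen moves from C4 to C6 with the double bond shifting to C4=C5, and the secondary allylic adduct is oxidised to the enone; both C4 epimers converge.

Step 10
Reactants: 12 (8aR)-6,8a-dimethyl-3-(propan-2-yl)-1,2,8,8a-tetrahydroazulen-4(5H)-one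
Product: 13 (4R,8aR)-6,8a-dimethyl-3-(propan-2-yl)-1,2,4,5,8,8a-hexahydroazulen-4-ol
Conditions: (S)-2-methyl-CBS-oxazaborolidine (20 mol%), catecholborane, PhMe, −78 °C
Reagents that add atoms: none
Why: Corey–Bakshi–Shibata reduction: the catalyst distinguishes the fully substituted alkenyl carbon C5 (large) from the C7 methylene (small), so the (S)-catalyst should give the (R)-carbinol, i.e. the 6β-hydroxyl, under reagent control; catecholborane does not hydroborate C8=C9 at this temperature.

Step 11
Reactants: 13 (4R,8aR)-6,8a-dimethyl-3-(propan-2-yl)-1,2,4,5,8,8a-hexahydroazulen-4-ol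
Product: 14 (1R,4R,5S,6R)-4,5-epoxydauc-8-en-6-ol (4β,5β-oxirane and 6β-hydroxyl)
Conditions: VO(acac)2 (5 mol%), t-BuOOH (1.1 equiv), CH2Cl2, 0 °C
Reagents that add atoms: tert-butyl hydroperoxide CC(C)(C)OO
Why: Vanadium-catalysed hydroxyl-directed epoxidation: the allylic alkoxide on vanadium delivers the peroxide oxygen to the face of C4=C5 on which the hydroxyl stands (β), which fixes the future C4–O configuration. The tetrasubstituted allylic alkene should react much faster than the homoallylic C8=C9.

Step 12
Reactants: 14 (1R,4R,5S,6R)-4,5-epoxydauc-8-en-6-ol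
Product: 17 (1R,4R,5R)-4β-hydroxydauc-8-en-6-one, via epoxy trimethylsilyl ether 15 (not isolated), via tertiary trimethylsilyl ether 16 (not isolated)
Conditions: TMSOTf (2.2 equiv), iPr2NEt (3 equiv), 4 Å MS, CH2Cl2, −78 to −40 °C; then HF·pyridine, THF, 0 °C
Reagents that add atoms: none
Why: After O-silylation, the silyl triflate activates the oxirane and the C6–H, anti to the C5–O bond, migrates to C5 with inversion (semipinacol-type 1,2-hydride shift of a 2,3-epoxy silyl ether, the non-aldol aldol rearrangement). This places H5 on the α face (trans ring fusion) and leaves the oxygen on C4 β, so C4 and C5 are set together from the oxirane face. The oxocarbenium ion at C6 loses silicon to give the ketone, and HF·pyridine frees the tertiary alcohol.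

Step 13
Reactants: 17 (1R,4R,5R)-4β-hydroxydauc-8-en-6-one
Product: 18 (1R,4R,5S,6S)-dauc-8-ene-4β,6α-diol
Conditions: Me4NBH(OAc)3, MeCN/AcOH (1:1), −30 °C
Reagents that add atoms: none
Why: Evans–Saksena reduction: the acetoxyborohydride exchanges onto the C4 hydroxyl and delivers hydride intramolecularly to the β face of the C6 carbonyl, which should give the 6α-alcohol (1,3-anti diol); the mildly acidic medium avoids retro-aldol and epimerisation at C5.

Step 14
Reactants: 18 (1R,4R,5S,6S)-dauc-8-ene-4β,6α-diol
Product: 19 (1R,4R,5S,6S,8R,9S)-8α,9α-epoxydaucane-4β,6α-diol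
Conditions: VO(acac)2 (5 mol%), t-BuOOH (1.2 equiv), CH2Cl2, 0 °C to rt
Reagents that add atoms: tert-butyl hydroperoxide CC(C)(C)OO
Why: Vanadium-catalysed epoxidation directed by the homoallylic 6α-hydroxyl delivers oxygen to the α face of C8=C9; the axial C1 methyl shields the β face, so directing and steric effects reinforce each other.

Step 15
Reactants: 19 (1R,4R,5S,6S,8R,9S)-8α,9α-epoxydaucane-4β,6α-diol
Product: 20 (1R,4R,5S,6S,8R,9S)-8α,9α-epoxy-4β-hydroxydaucan-6α-yl benzoate (target)
Conditions: BzCl, pyridine, DMAP (cat.), CH2Cl2, 0 °C to rt
Reagents that add atoms: benzoyl chloride O=C(Cl)c1ccccc1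
Why: DMAP-catalysed acylation of the secondary C6 hydroxyl; the tertiary C4 hydroxyl is too hindered to react and the basic medium protects the oxirane.

## Compound list

1 | 3-methylcyclopent-2-en-1-one | CC1=CC(=O)CC1 | starting material
2 | 2-bromo-3-methylcyclopent-2-en-1-one | CC1=C(Br)C(=O)CC1 | intermediate
3 | prop-2-yn-1-ol | C#CCO | starting material
4 | (2Z)-3-iodo-2-methylprop-2-en-1-ol | OC/C(C)=C\I | intermediate
5 | (2Z)-2-methyl-3-(4,4,5,5-tetramethyl-1,3,2-dioxaborolan-2-yl)prop-2-en-1-ol | OC/C(C)=C\B1OC(C)(C)C(C)(C)O1 | intermediate (not isolated)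
6 | 2-[(1Z)-3-hydroxy-2-methylprop-1-en-1-yl]-3-methylcyclopent-2-en-1-one | OC/C(C)=C\C1=C(C)CCC1=O | intermediate
7 | 2-[(1R,2S)-2-(hydroxymethyl)-2-methylcyclopropyl]-3-methylcyclopent-2-en-1-one | OC[C@@]1(C)C[C@H]1C2=C(C)CCC2=O | intermediate
8 | (1S,2R)-1-methyl-2-(2-methyl-5-oxocyclopent-1-en-1-yl)cyclopropane-1-carbaldehyde | O=C[C@@]1(C)C[C@H]1C2=C(C)CCC2=O | intermediate
9 | 2-[(1R,2R)-2-ethenyl-2-methylcyclopropyl]-3-methylcyclopent-2-en-1-one | C=C[C@@]1(C)C[C@H]1C2=C(C)CCC2=O | intermediate
10 | (8aR)-6,8a-dimethyl-1,2,8,8a-tetrahydroazulen-3(5H)-one (C4 ketone, C5=C6 and C8=C9) | O=C1CC[C@]2(C)CC=C(C)CC=C12 | intermediate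
11 | (8aR)-6,8a-dimethyl-3-(propan-2-yl)-1,2,3,5,8,8a-hexahydroazulen-3-ol (both epimers at the carbinol carbon) | CC(C)C1(O)CC[C@]2(C)CC=C(C)CC=C12 | intermediate
12 | (8aR)-6,8a-dimethyl-3-(propan-2-yl)-1,2,8,8a-tetrahydroazulen-4(5H)-one | CC(C)C1=C2C(=O)CC(C)=CC[C@@]2(C)CC1 | intermediate
13 | (4R,8aR)-6,8a-dimethyl-3-(propan-2-yl)-1,2,4,5,8,8a-hexahydroazulen-4-ol (6β-hydroxyl) | CC(C)C1=C2[C@H](O)CC(C)=CC[C@@]2(C)CC1 | intermediate
14 | (1R,4R,5S,6R)-4β,5β-epoxydauc-8-en-6β-ol | CC(C)[C@@]12O[C@@]13[C@H](O)CC(C)=CC[C@@]3(C)CC2 | intermediate
15 | (1R,4R,5S,6R)-4β,5β-epoxy-6β-(trimethylsilyloxy)dauc-8-ene | CC(C)[C@@]12O[C@@]13[C@H](O[Si](C)(C)C)CC(C)=CC[C@@]3(C)CC2 | intermediate (not isolated)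
16 | (1R,4R,5R)-4β-(trimethylsilyloxy)dauc-8-en-6-one | CC(C)[C@]1(O[Si](C)(C)C)CC[C@]2(C)CC=C(C)CC(=O)[C@H]21 | intermediate (not isolated)
17 | (1R,4R,5R)-4β-hydroxydauc-8-en-6-one (5α-H) | CC(C)[C@]1(O)CC[C@]2(C)CC=C(C)CC(=O)[C@H]21 | intermediate
18 | (1R,4R,5S,6S)-dauc-8-ene-4β,6α-diol | CC(C)[C@]1(O)CC[C@]2(C)CC=C(C)C[C@H](O)[C@H]21 | intermediate
19 | (1R,4R,5S,6S,8R,9S)-8α,9α-epoxydaucane-4β,6α-diol | CC(C)[C@]1(O)CC[C@]2(C)C[C@@H]3O[C@]3(C)C[C@H](O)[C@H]21 | intermediate
20 | (1R,4R,5S,6S,8R,9S)-8α,9α-epoxy-4β-hydroxydaucan-6α-yl benzoate | CC(C)[C@]1(O)CC[C@]2(C)C[C@@H]3O[C@]3(C)C[C@H](OC(=O)c3ccccc3)[C@H]21 | target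

## Step count and least certain steps

Total: 15 steps. Longest linear sequence: 14 steps (steps 2 to 15, from prop-2-yn-1-ol); step 1 is the only step off the main line.

Step 7 (key step). The methyl group on C1 points into the boat transition state and C1 is fully substituted, so the concerted shift may need a temperature at which reversible homolysis of the doubly allylic C6–C8 bond competes. That would epimerise the cyclopropane or close the ring without chirality transfer, lowering conversion and enantiomeric purity at C1. The fallback sets out from 2 and comes back at 10; it makes the quaternary centre by a separate sigmatropic relay and closes the seven-membered ring by metathesis. BINOL-catalysed asymmetric allylboration of the ketone of 2 with allyl pinacol boronate would give (1R)-2-bromo-3-methyl-1-(prop-2-en-1-yl)cyclopent-2-en-1-ol F1. Anionic oxy-Cope rearrangement (KH, 18-crown-6, THF) moves the allyl group suprafacially from C4 to C1 and gives (3R)-2-bromo-3-methyl-3-(prop-2-en-1-yl)cyclopentan-1-one F2. Zinc insertion into the C–Br bond (Reformatsky) forms the enolate regiospecifically at C5, and addition to 3-methylbut-3-enal gives the aldol (3R)-2-(1-hydroxy-3-methylbut-3-en-1-yl)-3-methyl-3-(prop-2-en-1-yl)cyclopentan-1-one F3. Dehydration (MsCl, Et3N, then DBU) gives (2E,3R)-3-methyl-2-(3-methylbut-3-en-1-ylidene)-3-(prop-2-en-1-yl)cyclopentan-1-one F4. Ring-closing metathesis with RuCl2(H2IMes)(=CH-C6H4-2-OiPr) (second-generation Hoveyda–Grubbs catalyst) closes C8=C9 and returns to 10.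

Step 12. The tetrasubstituted oxirane may ionise toward C4 instead of C5, or the C5 cation may be intercepted by a shift from the neighbouring quaternary C1, so that the hydride shift is bypassed; the desilylation may also dehydrate the tertiary aldol. The fallback sets out from 14 and comes back at 17; it replaces the cationic shift by a reductive opening. Dess–Martin oxidation of the C6 carbinol gives the epoxy ketone (1R,4R,5R)-4β,5β-epoxydauc-8-en-6-one F5. SmI2 (THF/MeOH, −78 °C) cleaves the C5–O bond α to the ketone and leaves the 4β-oxygen in place; protonation of the samarium enolate at C5, with equilibration toward the isomer that holds C6 anti to the isopropyl group, leads to 17.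

Step 4. The alkene to be cyclopropanated is part of an electron-poor cross-conjugated dienone and the ketone can bind zinc, so methylene transfer may be slow and face selection eroded; the enantiomeric ligand is available should the sense of induction on this substrate differ from the model. The fallback sets out from 4 and comes back at 7; it carries out the cyclopropanation before the coupling. The same ligand-controlled Simmons–Smith reaction on 4 gives [(1R,2R)-2-iodo-1-methylcyclopropyl]methanol F6. Iodine–lithium exchange (t-BuLi, 3 equiv, −78 °C), transmetalation with ZnCl2 and Negishi coupling with 2 (Pd(PPh3)4) with retention at the cyclopropyl carbon return to 7.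

Step 14. Face selection could be lowered by competing direction from the tertiary β-hydroxyl, and under the Lewis-acidic vanadium conditions the C4 hydroxyl could open the new oxirane transannularly at C8. The fallback sets out from 18 and comes back at 20; it gives up the directing group and relies on steric control. Benzoylation first (BzCl, pyridine, DMAP) gives (1R,4R,5S,6S)-4β-hydroxydauc-8-en-6α-yl benzoate F7, and epoxidation with mCPBA buffered by NaHCO3 then occurs from the α face, anti to the axial C1 methyl, to give 20.

## Further compounds

F1 | step 7 | (1R)-2-bromo-3-methyl-1-(prop-2-en-1-yl)cyclopent-2-en-1-ol | C=CC[C@]1(O)CCC(C)=C1Br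
F2 | step 7 | (3R)-2-bromo-3-methyl-3-(prop-2-en-1-yl)cyclopentan-1-one (both C2 epimers) | C=CC[C@@]1(C)CCC(=O)C1Br
F3 | step 7 | (3R)-2-(1-hydroxy-3-methylbut-3-en-1-yl)-3-methyl-3-(prop-2-en-1-yl)cyclopentan-1-one (mixture at C2 and the carbinol carbon) | C=CC[C@@]1(C)CCC(=O)C1C(O)CC(C)=C
F4 | step 7 | (2E,3R)-3-methyl-2-(3-methylbut-3-en-1-ylidene)-3-(prop-2-en-1-yl)cyclopentan-1-one | O=C1CC[C@](C)(CC=C)/C1=C\CC(C)=C
F5 | step 12 | (1R,4R,5R)-4β,5β-epoxydauc-8-en-6-one | CC(C)[C@@]12O[C@@]13C(=O)CC(C)=CC[C@@]3(C)CC2
F6 | step 4 | [(1R,2R)-2-iodo-1-methylcyclopropyl]methanol | OC[C@@]1(C)C[C@H]1I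
F7 | step 14 | (1R,4R,5S,6S)-4β-hydroxydauc-8-en-6α-yl benzoate | CC(C)[C@]1(O)CC[C@]2(C)CC=C(C)C[C@H](OC(=O)c3ccccc3)[C@H]21
A1 | alternative 1 | 2α-H-2-[(1S)-1-hydroxy-3-methylbut-3-en-1-yl]-3β-methyl-3α-(prop-2-en-1-yl)cyclopentan-1-one (configuration as in the target) | C=CC[C@@]1(C)CCC(=O)[C@@H]1[C@@H](O)CC(C)=C
A2 | alternative 1 | (1R,5S,6S)-6α-hydroxy-11,12,13-trinordauc-8-en-4-one | O=C1CC[C@]2(C)CC=C(C)C[C@H](O)[C@H]21
A3 | alternative 2 | methyl 2-diazo-2-(2-methyl-5-oxocyclopent-1-en-1-yl)acetate | COC(=O)C(=[N+]=[N-])C1=C(C)CCC1=O
A4 | alternative 2 | methyl (8aR)-6,8a-dimethyl-3-oxo-1,2,3,5,8,8a-hexahydroazulene-4-carboxylate | COC(=O)C1=C2C(=O)CC[C@]2(C)CC=C(C)C1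
A5 | alternative 3 | (3R)-3,6-dimethyl-3-(4-methyl-3-oxopentyl)cyclohept-5-en-1-one | CC(C)C(=O)CC[C@]1(C)CC=C(C)CC(=O)C1
A6 | alternative 3 | cis-fused aldol, the C4 and C5 epimer of 17 (4α-hydroxy, 5β-H) | CC(C)[C@@]1(O)CC[C@]2(C)CC=C(C)CC(=O)[C@@H]21
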